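The rate constants are invented; the flask was simulated.

You take over two flasks, and the first thing to ask of each is what will be left over: how much Ry has still not met Vo.

- Wednesday's: Ry 0.034 M; Vo 1.20 equiv; Qa 1.4 mM (held); time 3.0 min
- Thursday's: Ry 0.034 M; Vo 2.40 equiv; Qa 1.4 mM (held); time 3.0 min

    Ry + Vo → Ek (k1 = 0.20 M⁻¹ s⁻¹)
    Ve + Ek → Aj (k2 = 7.8 M⁻¹ s⁻¹)
    Qa ⇌ Ve, rate k3*(csat - [Ve]) (k3 = 0.034 s⁻¹, csat = 1.4 mM)
    Ek → Wy (k4 = 0.0089 s⁻¹)

- at the start none of Ve is dissolved
- run time (Wednesday's): 3.0 min

1. which of these there is most of at the end, counted by the Ry in it, Wednesday's (Ek / Aj / Ry)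
2. which of these there is most of at the end, counted by the Ry in it, Thursday's (Ek / Aj / Ry)
3. amount of the one of these that there is most of at the end, in percent of the Ry charged, Wednesday's
4. amount of the one of these that there is most of at the end, in percent of the Ry charged, Thursday's

Each flask is heading for an end state of Aj and Wy, with Ry as the limiting reagent, so what you need to know is how far along you will find it. Ry and Vo stand in the first step and in no other, so they fall by equal amounts and their second-order decline can be integrated by hand. Let r be the equivalents of Vo, let x be the first rate constant times the Ry charge times the time (1.22 here), and let E be e raised to x times (r minus one). The unspent fraction of Ry is then (r minus one) over (r times E minus one).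

For Wednesday's this unspent fraction 37.5 % is the number to expect, and for Thursday's it is 11.4 %. Qa stands nowhere in the rule, so leave the gas alone if Ry spent is what you are watching. Gas arriving at its full rate brings 25.2 % of the charge, which is less than Wednesday's Ry but more than Thursday's. That ceiling bounds Aj and not Ek, so it puts Aj below Wednesday's Ry. Ek draws on the 62.5 % of Ry spent in Wednesday's, but the half-life of Ek by the step to Wy, 1.3 min, is shorter than the 3.0 min of the run, so Ek leaks to Wy while it is being made. On that judgement, which is no bound, I name Ry for Wednesday's and expect Ek below it. For Thursday's my reckoning stops: I expect the top place to go to Ek or Aj, and I give no figure.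

The forecast says Ry at 37.5 % for Wednesday's and Ek at 21.5 % for Thursday's, reasoning “so on Thursday the extra Ek piles up”.

The simulation gives Ry at 37.5 % and Ek at 23.0 %. Wednesday's 37.5 % stands against 37.5 % in the flask. The neighbour of Thursday's with 0.600 equiv of Vo reckons to 63.3 % by the same rule and holds 63.3 % Ry. Wednesday's has not come to rest at 3.0 min. At 30.0 min the rule gives 1.55 % Ry and the flask holds 1.55 %, with Ek down to 0.126 %, Aj up from 14.2 % to 37.8 % and Wy up from 30.7 % to 60.5 %. Thursday's at that time holds Aj at 30.1 % and Wy at 69.9 %.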